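The route cuts the C8–O–C4' ether at the O–C4' bond. Ring B carries its ether oxygen at C4' between the methoxy-bearing carbons C3' and C5'; this 2-alkoxyresorcinol pattern is the aromatized form of a 2-alkoxycyclohexane-1,3-dione, so the crowded aryl ether bond is made while ring B is still a saturated dione. A rhodium carbenoid from a 2-diazo-1,3-dione inserts into the O–H bond of the C8 alcohol, joining both halves in one operation without touching C7 or C8. The alcohol partner is the lactate-derived erythro diol carrying a silyl ether on the C7 oxygen; the diazo partner carries an ester at C1' from which the allyl group is built after aromatization.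

Key step: step 8

Abbreviation: TBS = tert-butyldimethylsilyl.

Assumption: neolignan numbering is used (ring A is the 3,4,5-trimethoxyphenyl ring on C7, ring B the primed ring on the C8 oxygen); the carbenoid insertion product and the two ring B intermediates that follow it are mixtures of tautomers and of epimers at the ester-bearing ring carbon, all converging on one arene, so that carbon is drawn without configuration.

Step 1
Reactants: 1 methyl (R)-lactate
Product: 2 methyl (R)-2-(benzyloxy)propanoate
Conditions: BnOC(=NH)CCl3, TfOH (cat.), cyclohexane/CH2Cl2, rt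
Reagents that add atoms: benzyl 2,2,2-trichloroacetimidate, N=C(OCc1ccccc1)C(Cl)(Cl)Cl
Why: Acid-catalysed trichloroacetimidate O-benzylation alkylates the hydroxyl without base, so the lactate stereocenter (the future C8) should not epimerize.

Step 2
Reactants: 2 methyl (R)-2-(benzyloxy)propanoate
Product: 3 (R)-2-(benzyloxy)-N-methoxy-N-methylpropanamide
Conditions: MeNHOMe·HCl, iPrMgCl, THF, −20 to 0 °C
Reagents that add atoms: N,O-dimethylhydroxylamine hydrochloride, CNOC.Cl
Why: Weinreb amide formation by aminolysis of the ester with the magnesium amide is faster below 0 °C than enolization, so C8 stays intact.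

Step 3
Reactants: 3 (R)-2-(benzyloxy)-N-methoxy-N-methylpropanamide; 4 5-bromo-1,2,3-trimethoxybenzene
Product: 6 (R)-2-(benzyloxy)-1-(3,4,5-trimethoxyphenyl)propan-1-one, via aryl Grignard reagent 5 (not isolated)
Conditions: Mg, THF, reflux; then 3, THF, 0 °C; 1 M HCl quench
Reagents that add atoms: none
Why: Weinreb ketone synthesis: the aryl Grignard reagent adds once to give a magnesium-chelated tetrahedral adduct that collapses to the ketone only on acidic quench, which prevents over-addition and base-mediated racemization at C8.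

Step 4
Reactants: 6 (R)-2-(benzyloxy)-1-(3,4,5-trimethoxyphenyl)propan-1-one
Product: 7 (1S,2R)-2-(benzyloxy)-1-(3,4,5-trimethoxyphenyl)propan-1-ol
Conditions: Zn(BH4)2, Et2O, −20 °C
Reagents that add atoms: none
Why: Chelation-controlled (Cram chelate) hydride reduction: zinc bridges the carbonyl and benzyloxy oxygens and hydride adds to the face anti to the C8 methyl group, which sets C7 as S and gives the anti (erythro) relationship.

Step 5
Reactants: 7 (1S,2R)-2-(benzyloxy)-1-(3,4,5-trimethoxyphenyl)propan-1-ol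
Product: 8 benzyl (1S,2R)-1-(TBS-oxy)-1-(3,4,5-trimethoxyphenyl)propan-2-yl ether
Conditions: TBSOTf, 2,6-lutidine, CH2Cl2, −78 to 0 °C
Reagents that add atoms: tert-butyldimethylsilyl trifluoromethanesulfonate, CC(C)(C)[Si](C)(C)OS(=O)(=O)C(F)(F)F
Why: Silylation of the hindered secondary benzylic alcohol with a silyl triflate and a non-nucleophilic base is fast at low temperature and masks the C7 oxygen, so that only the C8 oxygen is free in the key step.

Step 6
Reactants: 8 benzyl (1S,2R)-1-(TBS-oxy)-1-(3,4,5-trimethoxyphenyl)propan-2-yl ether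
Product: 9 (1S,2R)-1-(TBS-oxy)-1-(3,4,5-trimethoxyphenyl)propan-2-ol
Conditions: H2 (1 atm), 10% Pd/C, EtOAc, rt
Reagents that add atoms: none
Why: Catalytic hydrogenolysis in a neutral aprotic solvent should cleave the O–CH2Ph bond much faster than the hindered benzylic C–O bond of the silyl ether, exposes the electron-rich ring A to no quinone oxidant, and involves no base that could trigger silyl migration.

Step 7
Reactants: 10 methyl 3,5-dioxocyclohexane-1-carboxylate
Product: 11 methyl 4-diazo-3,5-dioxocyclohexane-1-carboxylate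
Conditions: 4-acetamidobenzenesulfonyl azide, Et3N, MeCN, 0 °C to rt
Reagents that add atoms: 4-acetamidobenzenesulfonyl azide, CC(=O)Nc1ccc(cc1)S(=O)(=O)N=[N+]=[N-]
Why: Regitz diazo transfer: the ammonium enolate of the 1,3-dione attacks the terminal azide nitrogen and loss of the sulfonamide leaves the 2-diazo-1,3-dione, the ester-bearing carbon being too weakly acidic to compete.

Step 8
Reactants: 9 (1S,2R)-1-(TBS-oxy)-1-(3,4,5-trimethoxyphenyl)propan-2-ol; 11 methyl 4-diazo-3,5-dioxocyclohexane-1-carboxylate
Product: 12 methyl 4-{[(1S,2R)-1-(TBS-oxy)-1-(3,4,5-trimethoxyphenyl)propan-2-yl]oxy}-3,5-dioxocyclohexane-1-carboxylate (keto and enol forms)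
Conditions: Rh2(OAc)4 (2 mol%), PhCF3, 80 °C, 4 Å MS, slow addition of 11 (1.5 equiv)
Reagents that add atoms: none
Why: Dirhodium tetraacetate expels N2 from 11 to give an electrophilic acceptor/acceptor rhodium carbenoid; the C8 hydroxyl oxygen of 9 attacks it to form an oxonium ylide, and a 1,2-proton shift releases the catalyst and the 2-alkoxy-1,3-dione, which should exist mainly as its enol. This is the established rhodium carbenoid O–H insertion of 2-diazocyclohexane-1,3-diones into alcohols, which accepts secondary and hindered alcohols because the bond forms at oxygen on a ring carbon that is not yet part of a crowded arene. No ring is closed and no stereocenter of the target is formed: the C8–O bond is never broken, so C7 and C8 keep their configurations, and the new stereo-elements in ring B vanish on aromatization. The step needs reaction at a single hydroxyl, which the silyl ether on the C7 oxygen guarantees, and O–H insertion in preference to attack on the electron-rich ring A, which the higher nucleophilicity of the free hydroxyl and the doubly flanked open positions of ring A should secure. Slow addition of 11 keeps the carbenoid concentration low, which suppresses carbene dimerization and insertion into the enol O–H of the product, and the dry deactivated solvent excludes water insertion and solvent arylation.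

Step 9
Reactants: 12 methyl 4-{[(1S,2R)-1-(TBS-oxy)-1-(3,4,5-trimethoxyphenyl)propan-2-yl]oxy}-3,5-dioxocyclohexane-1-carboxylate
Product: 13 methyl 4-{[(1S,2R)-1-(TBS-oxy)-1-(3,4,5-trimethoxyphenyl)propan-2-yl]oxy}-3-methoxy-5-oxocyclohex-3-ene-1-carboxylate
Conditions: Me3SiCHN2, MeOH/toluene, 0 °C to rt
Reagents that add atoms: trimethylsilyldiazomethane, C[Si](C)(C)C=[N+]=[N-]
Why: O-Methylation of the acidic enol (a vinylogous acid) by a diazomethane equivalent takes place on oxygen only, which gives the vinylogous ester and avoids C-methylation at the alkoxy-bearing carbon.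

Step 10
Reactants: 13 methyl 4-{[(1S,2R)-1-(TBS-oxy)-1-(3,4,5-trimethoxyphenyl)propan-2-yl]oxy}-3-methoxy-5-oxocyclohex-3-ene-1-carboxylate
Product: 15 methyl 4-{[(1S,2R)-1-(TBS-oxy)-1-(3,4,5-trimethoxyphenyl)propan-2-yl]oxy}-3-hydroxy-5-methoxybenzoate, via silyl dienol ether 14 (not isolated)
Conditions: LiN(iPr)2, THF, −78 °C; Me3SiCl; then Pd(OAc)2 (1.1 equiv), MeCN, rt
Reagents that add atoms: none
Why: Saegusa–Ito oxidation: the kinetic enolate at the methylene next to the ketone is trapped as the silyl dienol ether, palladium diacetate converts it into a palladium enolate that undergoes β-hydride elimination towards the ester-bearing carbon, and tautomerization of the resulting keto form gives the phenol under non-acidic conditions that spare the benzylic silyl ether.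

Step 11
Reactants: 15 methyl 4-{[(1S,2R)-1-(TBS-oxy)-1-(3,4,5-trimethoxyphenyl)propan-2-yl]oxy}-3-hydroxy-5-methoxybenzoate
Product: 16 methyl 4-{[(1S,2R)-1-(TBS-oxy)-1-(3,4,5-trimethoxyphenyl)propan-2-yl]oxy}-3,5-dimethoxybenzoate
Conditions: MeI, K2CO3, DMF, rt
Reagents that add atoms: methyl iodide, CI
Why: Williamson O-methylation of the only acidic O–H, the phenol, completes the C3'/C5' dimethoxy pattern of ring B.

Step 12
Reactants: 16 methyl 4-{[(1S,2R)-1-(TBS-oxy)-1-(3,4,5-trimethoxyphenyl)propan-2-yl]oxy}-3,5-dimethoxybenzoate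
Product: 17 (4-{[(1S,2R)-1-(TBS-oxy)-1-(3,4,5-trimethoxyphenyl)propan-2-yl]oxy}-3,5-dimethoxyphenyl)methanol
Conditions: iBu2AlH, CH2Cl2, −78 to 0 °C; aqueous potassium sodium tartrate work-up
Reagents that add atoms: none
Why: Hydride reduction of the only carbonyl group, the aryl ester, by excess aluminium hydride reagent gives the benzylic alcohol, while aryl ethers and the silyl ether are inert.

Step 13
Reactants: 17 (4-{[(1S,2R)-1-(TBS-oxy)-1-(3,4,5-trimethoxyphenyl)propan-2-yl]oxy}-3,5-dimethoxyphenyl)methanol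
Product: 18 4-{[(1S,2R)-1-(TBS-oxy)-1-(3,4,5-trimethoxyphenyl)propan-2-yl]oxy}-3,5-dimethoxybenzyl bromide
Conditions: CBr4, PPh3, CH2Cl2, 0 °C
Reagents that add atoms: carbon tetrabromide, BrC(Br)(Br)Br
Why: The Appel reaction converts the primary benzylic alcohol into the bromide through an alkoxyphosphonium ion under essentially neutral conditions that should leave the secondary benzylic silyl ether untouched.

Step 14
Reactants: 18 4-{[(1S,2R)-1-(TBS-oxy)-1-(3,4,5-trimethoxyphenyl)propan-2-yl]oxy}-3,5-dimethoxybenzyl bromide; 19 tributyl(vinyl)stannane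
Product: 20 5-allyl-2-{[(1S,2R)-1-(TBS-oxy)-1-(3,4,5-trimethoxyphenyl)propan-2-yl]oxy}-1,3-dimethoxybenzene
Conditions: Pd(PPh3)4 (5 mol%), toluene, 80 °C
Reagents that add atoms: none
Why: Stille cross-coupling: oxidative addition of the benzylic C–Br bond to zerovalent palladium, vinyl transfer from tin and reductive elimination form the C7'–C8' bond and hence the allyl group under neutral conditions.

Step 15
Reactants: 20 5-allyl-2-{[(1S,2R)-1-(TBS-oxy)-1-(3,4,5-trimethoxyphenyl)propan-2-yl]oxy}-1,3-dimethoxybenzene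
Product: 21 (1S,2R)-2-(4-allyl-2,6-dimethoxyphenoxy)-1-(3,4,5-trimethoxyphenyl)propan-1-ol
Conditions: Bu4NF, THF, 0 °C to rt
Reagents that add atoms: none
Why: Fluoride-mediated desilylation, driven by the strong Si–F bond, cleaves only the silyl ether and leaves the allyl group, the aryl ethers and both stereocenters unchanged.

Compound list
1 | methyl (R)-lactate | C[C@@H](O)C(=O)OC | starting material
2 | methyl (R)-2-(benzyloxy)propanoate | C[C@@H](OCc1ccccc1)C(=O)OC | intermediate
3 | (R)-2-(benzyloxy)-N-methoxy-N-methylpropanamide | C[C@@H](OCc1ccccc1)C(=O)N(C)OC | intermediate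
4 | 5-bromo-1,2,3-trimethoxybenzene | COc1cc(Br)cc(OC)c1OC | starting material
5 | (3,4,5-trimethoxyphenyl)magnesium bromide | COc1cc([Mg]Br)cc(OC)c1OC | intermediate
6 | (R)-2-(benzyloxy)-1-(3,4,5-trimethoxyphenyl)propan-1-one | C[C@@H](OCc1ccccc1)C(=O)c1cc(OC)c(OC)c(OC)c1 | intermediate
7 | (1S,2R)-2-(benzyloxy)-1-(3,4,5-trimethoxyphenyl)propan-1-ol | c1ccccc1CO[C@H](C)[C@@H](O)c1cc(OC)c(OC)c(OC)c1 | intermediate
8 | benzyl (1S,2R)-1-(TBS-oxy)-1-(3,4,5-trimethoxyphenyl)propan-2-yl ether | c1ccccc1CO[C@H](C)[C@@H](O[Si](C)(C)C(C)(C)C)c1cc(OC)c(OC)c(OC)c1 | intermediate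
9 | (1S,2R)-1-(TBS-oxy)-1-(3,4,5-trimethoxyphenyl)propan-2-ol | O[C@H](C)[C@@H](O[Si](C)(C)C(C)(C)C)c1cc(OC)c(OC)c(OC)c1 | intermediate
10 | methyl 3,5-dioxocyclohexane-1-carboxylate | COC(=O)C1CC(=O)CC(=O)C1 | starting material
11 | methyl 4-diazo-3,5-dioxocyclohexane-1-carboxylate | COC(=O)C1CC(=O)C(=[N+]=[N-])C(=O)C1 | intermediate
12 | methyl 4-{[(1S,2R)-1-(TBS-oxy)-1-(3,4,5-trimethoxyphenyl)propan-2-yl]oxy}-3,5-dioxocyclohexane-1-carboxylate | COC(=O)C1CC(=O)C(O[C@H](C)[C@@H](O[Si](C)(C)C(C)(C)C)c2cc(OC)c(OC)c(OC)c2)C(=O)C1 | intermediate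
13 | methyl 4-{[(1S,2R)-1-(TBS-oxy)-1-(3,4,5-trimethoxyphenyl)propan-2-yl]oxy}-3-methoxy-5-oxocyclohex-3-ene-1-carboxylate | COC(=O)C1CC(OC)=C(O[C@H](C)[C@@H](O[Si](C)(C)C(C)(C)C)c2cc(OC)c(OC)c(OC)c2)C(=O)C1 | intermediate
14 | methyl 4-{[(1S,2R)-1-(TBS-oxy)-1-(3,4,5-trimethoxyphenyl)propan-2-yl]oxy}-3-methoxy-5-[(trimethylsilyl)oxy]cyclohexa-3,5-diene-1-carboxylate | COC(=O)C1CC(OC)=C(O[C@H](C)[C@@H](O[Si](C)(C)C(C)(C)C)c2cc(OC)c(OC)c(OC)c2)C(O[Si](C)(C)C)=C1 | intermediate
15 | methyl 4-{[(1S,2R)-1-(TBS-oxy)-1-(3,4,5-trimethoxyphenyl)propan-2-yl]oxy}-3-hydroxy-5-methoxybenzoate | COC(=O)c1cc(O)c(O[C@H](C)[C@@H](O[Si](C)(C)C(C)(C)C)c2cc(OC)c(OC)c(OC)c2)c(OC)c1 | intermediate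
16 | methyl 4-{[(1S,2R)-1-(TBS-oxy)-1-(3,4,5-trimethoxyphenyl)propan-2-yl]oxy}-3,5-dimethoxybenzoate | COC(=O)c1cc(OC)c(O[C@H](C)[C@@H](O[Si](C)(C)C(C)(C)C)c2cc(OC)c(OC)c(OC)c2)c(OC)c1 | intermediate
17 | (4-{[(1S,2R)-1-(TBS-oxy)-1-(3,4,5-trimethoxyphenyl)propan-2-yl]oxy}-3,5-dimethoxyphenyl)methanol | OCc1cc(OC)c(O[C@H](C)[C@@H](O[Si](C)(C)C(C)(C)C)c2cc(OC)c(OC)c(OC)c2)c(OC)c1 | intermediate
18 | 4-{[(1S,2R)-1-(TBS-oxy)-1-(3,4,5-trimethoxyphenyl)propan-2-yl]oxy}-3,5-dimethoxybenzyl bromide | BrCc1cc(OC)c(O[C@H](C)[C@@H](O[Si](C)(C)C(C)(C)C)c2cc(OC)c(OC)c(OC)c2)c(OC)c1 | intermediate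
19 | tributyl(vinyl)stannane | C=C[Sn](CCCC)(CCCC)CCCC | starting material
20 | 5-allyl-2-{[(1S,2R)-1-(TBS-oxy)-1-(3,4,5-trimethoxyphenyl)propan-2-yl]oxy}-1,3-dimethoxybenzene | C=CCc1cc(OC)c(O[C@H](C)[C@@H](O[Si](C)(C)C(C)(C)C)c2cc(OC)c(OC)c(OC)c2)c(OC)c1 | intermediate
21 | (1S,2R)-2-(4-allyl-2,6-dimethoxyphenoxy)-1-(3,4,5-trimethoxyphenyl)propan-1-ol | C=CCc1cc(OC)c(O[C@H](C)[C@@H](O)c2cc(OC)c(OC)c(OC)c2)c(OC)c1 | target

Total step count: 15.
Longest linear sequence: 14 steps (steps 1–6 and 8–15, from methyl (R)-lactate 1); the diazo dione 11 is made in one step (step 7) on the side.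

Steps most likely to fail

1. Step 8 (key step). Capture of the short-lived carbenoid by the hindered C8 hydroxyl may lose out to carbene dimerization, to attack on the electron-rich ring A or to insertion into the enol O–H of the product, so that conversion of 9 stalls. The fallback uses known chemistry, sets out from aryl bromide 4 through its Grignard reagent 5 and rejoins the route at the target 21. The C8–O–C4' bond is made instead by Mitsunobu displacement on a lactate with the intact ring B phenol. Methyl (S)-lactate (C[C@H](O)C(=O)OC) and commercial 4-allyl-2,6-dimethoxyphenol (C=CCc1cc(OC)c(O)c(OC)c1), with PPh3 and diisopropyl azodicarboxylate in THF, should give with inversion methyl (R)-2-(4-allyl-2,6-dimethoxyphenoxy)propanoate F1. MeNHOMe·HCl and iPrMgCl convert this into (R)-2-(4-allyl-2,6-dimethoxyphenoxy)-N-methoxy-N-methylpropanamide F2. Addition of 5 gives (R)-2-(4-allyl-2,6-dimethoxyphenoxy)-1-(3,4,5-trimethoxyphenyl)propan-1-one F3, and chelation-controlled reduction with Zn(BH4)2 should deliver 21 directly, with no silyl protection needed.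

2. Step 10. Incomplete enolization, hydrolysis of the silyl dienol ether before oxidation, or slow palladium enolate formation on the crowded diene would return unoxidized 13. The fallback sets out from 13 and rejoins at 15 by selenoxide elimination. Deprotonation of 13 with LiN(iPr)2 and trapping with PhSeCl at −78 °C should give methyl 4-{[(1S,2R)-1-(TBS-oxy)-1-(3,4,5-trimethoxyphenyl)propan-2-yl]oxy}-3-methoxy-5-oxo-6-(phenylselanyl)cyclohex-3-ene-1-carboxylate F4. Oxidation with one equivalent of mCPBA at −78 °C and warming in the presence of iPr2NH should then effect syn-elimination and tautomerization to 15.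

3. Step 14. Slow transfer of the vinyl group from tin to palladium may allow homocoupling of the benzylic bromide, and a palladium hydride may move the new double bond into conjugation with ring B. The fallback sets out from 18 and rejoins at 20. It replaces palladium catalysis by organocopper substitution: vinylmagnesium bromide with catalytic CuI in THF at −30 °C should form the same C7'–C8' bond by an SN2-type pathway in which no metal hydride arises. No new intermediate is involved.

Further compounds
F1 | step 8 | methyl (R)-2-(4-allyl-2,6-dimethoxyphenoxy)propanoate | C=CCc1cc(OC)c(O[C@H](C)C(=O)OC)c(OC)c1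
F2 | step 8 | (R)-2-(4-allyl-2,6-dimethoxyphenoxy)-N-methoxy-N-methylpropanamide | C=CCc1cc(OC)c(O[C@H](C)C(=O)N(C)OC)c(OC)c1
F3 | step 8 | (R)-2-(4-allyl-2,6-dimethoxyphenoxy)-1-(3,4,5-trimethoxyphenyl)propan-1-one | C=CCc1cc(OC)c(O[C@H](C)C(=O)c2cc(OC)c(OC)c(OC)c2)c(OC)c1
F4 | step 10 | methyl 4-{[(1S,2R)-1-(TBS-oxy)-1-(3,4,5-trimethoxyphenyl)propan-2-yl]oxy}-3-methoxy-5-oxo-6-(phenylselanyl)cyclohex-3-ene-1-carboxylate | COC(=O)C1CC(OC)=C(O[C@H](C)[C@@H](O[Si](C)(C)C(C)(C)C)c2cc(OC)c(OC)c(OC)c2)C(=O)C1[Se]c1ccccc1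
F0 | step 14 | none | none
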